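Two questions stand on this flask, and both are fractions.

all flasks: gas 110 mM (held)

| flask | solid substrate | remark | time |
|---|---|---|---|
| maple | 2 M | the very flask that is asked about, followed so far |  |
| elm | 3 M | run made earlier |  |
| flask | 2.0 M |  | 15 min |

- amount of target at 15 min, in percent of the solid substrate charged
- concentration of starting material in solution at 15 min, in percent of saturation

| run | time / min | target / % | starting material / % |
|---|---|---|---|
| maple | 0.500 | 1.3 | 1.5 |
| maple | 1.00 | 2.0 | 2.2 |
| maple | 2.50 | 4.3 | 3.3 |
| maple | 6.00 | 5.8 | 4.3 |
| elm | 2.50 | 2.5 | 2.5 |
| elm | 5.00 | 3.4 | 2.4 |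
| elm | 8.00 | 4.0 | 2.8 |
| elm | 10.0 | 3.6 | 3.0 |

(each reading ± 0.3 percentage points)

I read the target columns first. Maple reaches 5.8% of its charge at 6.00 min. Elm, charged with 3 M, reads 4.0% at 8.00 min and 3.6% at 10.0 min; these lie 0.4 percentage points apart, with a scatter of 0.3 points, so I take them as one plateau. Elm's fraction is lower than maple's, so I restate it for the asked charge. My level is the mean of those two elm fractions multiplied by elm's charge over the asked charge: 5.70%. Maple's last reading lies 0.1 points from it, and the two come from different runs. The starting-material columns, restated likewise, give 4.35% from elm against maple's 4.3%. I commit to the level for target, but these columns show me no saturation value, so I give no number for the second question.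

The forecast says 6% and 88%, holding that “Dissolution is limited by solubility, not by the amount of solid.” Its target is higher than my level.

The flask gives 6.34% and 96.2%.

    starting material + reagent ⇌ target (K = 12.0 L mol⁻¹, k = 0.480 L mol⁻¹ s⁻¹)
    starting material + reagent ⇌ isomer of the product (K = 26.0 L mol⁻¹, k = 0.0880 L mol⁻¹ s⁻¹)
    solid substrate ⇌ starting material, rate k3*(cs3 - [starting material]) while solid is left; crystals form when [starting material] > cs3 (solubility = 0.100 M, k = 0.0300 s⁻¹)
    gas ⇌ reagent, rate k4*(csat - [reagent]) (kL = 8.80 s⁻¹)

The forecast's target falls within its margin, and its saturation is 8.2 points low. With reagent at 0.110 M, both product steps run pseudo-first-order in starting material. The flask holds 5.81% of target at 7.50 min, close to my level, and 6.34% at 15.0 min, which is 1.11 times that level. Restated for the neighbouring flask, like this one but charged with 1.2 M, the level becomes 9.50%. At 15.0 min, that neighbouring flask holds 10.6% of target.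

The earlier runs and the new flask were generated by integration with made-up constants; noise was put on by code.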